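Ring A is closed through the C2–C3 bond. The C19 carboxyl on C4 makes C3 the β-carbon of a 2-substituted acrylic acid, so a primary C2 radical on the two-carbon arm of C10 adds to C3 in a 6-endo cyclization; with C5 and C10 already set, this delivers the trans-decalin, and later methylation of the C4 enolate anti to C20 completes the quaternary centre. The precursor is a 2,3-seco-labdane cyclohexanone mapped onto (1R,5R)-verbenone: its six-membered ring is ring B, its vinylic methyl is C20, its carbonyl is C8 (later C17 methylene) and the cyclobutane C(CH3)2 carbon is opened out to C4 with C3 and C19.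

Key step: step 8

Remarks on the chemistry: labdane numbering (C1–C20) is used for all intermediates, and β means the face of the C10 methyl group. Compound 1 is taken as the commercial (+)-enantiomer of verbenone. Compounds 18–20 are C4 epimer mixtures, which converge in step 11.

Step 1
Reactants: 1 (1R,5R)-(+)-verbenone; 2 vinylmagnesium bromide
Product: 3 silyl enol ether of 4-methyl-4-vinylnopinone (vinyl anti to the C(CH3)2 bridge)
Conditions: CuBr·SMe2 (10 mol %), Me3SiCl, LiCl, THF, −78 to −40 °C
Reagents that add atoms: vinylmagnesium bromide (2) C=C[Mg]Br; chlorotrimethylsilane C[Si](C)(C)Cl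
Why: Copper-catalysed, silyl-chloride-accelerated conjugate addition of the vinyl Grignard reagent should occur on the enone face opposite the C(CH3)2 bridge, which sets quaternary C10 (CH3 on the bridge side, vinyl = C1/C2 trans to the future C4), and the enolate is trapped regiospecifically as the C8–C9 silyl enol ether.

Step 2
Reactants: 3 silyl enol ether; 4 but-3-en-2-one
Product: 7 bicyclic diketone (3-oxobutyl chain syn to the bridge), via silyl enol ether adduct 5 (not isolated), via potassium enolate 6 (not isolated)
Conditions: Me3SiOTf (5 mol %), CH2Cl2, −78 °C; solvent switch, KH, THF, 0 °C to rt; 1 M HCl, −78 to 0 °C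
Reagents that add atoms: but-3-en-2-one (4) C=CC(C)=O
Why: Mukaiyama–Michael addition forms C9–C11 with silyl transfer to the new enol ether 5; KH then removes the only enolisable proton of the C8 ketone (the other α-carbon is a bridgehead, Bredt's rule, and the methyl ketone is masked), and kinetic protonation of enolate 6 from the open face anti to the bridge should leave the side chain on the bridge side, which is the 9α-H configuration of the target, while the acid also hydrolyses the enol ether.

Step 3
Reactants: 7 bicyclic diketone; 8 triethyl phosphonoacetate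
Product: 9 (E)-enoate
Conditions: NaH, THF, 0 °C to rt (7 added to the preformed phosphonate anion)
Reagents that add atoms: triethyl phosphonoacetate (8) CCOC(=O)CP(=O)(OCC)OCC
Why: Horner–Wadsworth–Emmons olefination should select the unhindered methyl ketone over the hindered bicyclic ketone and favour the E-enoate (the Z isomer is removed by chromatography), and the weakly basic phosphonate anion should not enolise C9.

Step 4
Reactants: 9 (E)-enoate
Product: 11 primary iodide, via alkyl-9-BBN borane 10 (not isolated)
Conditions: 9-BBN, THF, 0 °C to rt; then NaI, TsNClNa (chloramine-T), aq. MeOH, rt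
Reagents that add atoms: sodium iodide [Na+].[I-]
Why: Anti-Markovnikov hydroboration of the only electron-rich terminal alkene with 9-BBN, followed by iododeboronation of the primary B–C bond by iodine monochloride generated in the flask, should give the C2 iodide, because the conjugated ester alkene and the hindered ketone react much more slowly.

Step 5
Reactants: 11 primary iodide
Product: 14 isopropenyl cyclohexanone, via iodo silyl enol ether 12 (not isolated), via isopropenyl silyl enol ether 13 (not isolated)
Conditions: Me3SiI, CH2Cl2, −40 to 0 °C; DBU, 0 °C to rt; 1 M HCl, THF, 0 °C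
Reagents that add atoms: none
Why: O-Silylation of the ketone and strain release should cleave the cyclobutane bond between the α-bridgehead carbon (C7) and the C(CH3)2 carbon (future C4), as in acid-mediated fragmentations of nopinone-type ketones, giving the C7–C8 silyl enol ether and tertiary iodide 12; E2 elimination with DBU toward a methyl group (the tetrasubstituted exocyclic alternative is disfavoured by allylic strain against quaternary C10) gives the isopropenyl group, and cold acid unmasks C8 without enolisation toward C9, so C5, C9 and C10 are untouched.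

Step 6
Reactants: 14 isopropenyl cyclohexanone
Product: 15 allylic alcohol
Conditions: SeO2 (30 mol %), t-BuOOH, CH2Cl2, rt
Reagents that add atoms: tert-butyl hydroperoxide CC(C)(C)OO
Why: SeO2-catalysed allylic oxidation (ene reaction, then 2,3-sigmatropic shift) should hydroxylate the methyl group of the 1,1-disubstituted alkene, the usual site for isopropenyl groups, while the electron-poor enoate is much less reactive.

Step 7
Reactants: 15 allylic alcohol
Product: 17 acrylic acid, via enal 16 (not isolated)
Conditions: MnO2, CH2Cl2, rt; filter; NaClO2, NaH2PO4, 2-methyl-2-butene, t-BuOH/H2O, 0 °C to rt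
Reagents that add atoms: sodium chlorite [Na+].[O-]Cl=O
Why: MnO2 oxidises only the allylic alcohol to enal 16, and the Pinnick oxidation converts the aldehyde into the 2-substituted acrylic acid without touching the ketone, the alkyl iodide or the alkenes.

Step 8
Reactants: 17 acrylic acid
Product: 18 trans-decalin keto acid (C4 epimer mixture)
Conditions: Bu3SnH (slow addition), AIBN (20 mol %), benzene (0.01 M), 80 °C
Reagents that add atoms: none
Why: Bu3Sn• abstracts iodine from C2, the primary radical adds to C3, the unsubstituted β-carbon of the 2-substituted acrylic acid, and the resulting tertiary α-carboxy radical at C4 is reduced by Bu3SnH. The closest known reaction type is the Giese-type cyclisation of 5-substituted hex-5-enyl radicals onto α-substituted acrylates, which prefer the six-membered ring. Ring A closes in the 6-endo-trig mode through a chair transition state in which the two reacting arms are equatorial and trans on ring B, so the trans ring fusion follows from the C5 and C10 centres set in steps 1 and 5. The only new stereocentre is C4 (hydrogen delivered by the tin hydride, not controlled), and it is planarised again in step 11. The step needs 6-endo over 5-exo selectivity, which the fully substituted C4 secures (attack there would give an unstabilised primary radical) together with polarity matching at C3. Premature reduction and 1,5-hydrogen shifts are suppressed by slow addition of Bu3SnH at high dilution, and the distant trisubstituted enoate and the ketone are not competitive acceptors.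

Step 9
Reactants: 18 trans-decalin keto acid
Product: 19 exocyclic methylene acid
Conditions: Zn, CH2Br2, TiCl4, THF, 0 °C to rt (excess reagent)
Reagents that add atoms: dibromomethane BrCBr
Why: Takai–Lombardo methylenation converts hindered, enolisable ketones into methylene compounds under non-basic conditions, so C9 should not epimerise; esters are inert and the acid is carried as its zinc carboxylate.

Step 10
Reactants: 19 exocyclic methylene acid
Product: 20 allylic alcohol acid
Conditions: i-Bu2AlH (3.5 equiv), CH2Cl2, −78 °C
Reagents that add atoms: none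
Why: i-Bu2AlH reduces the conjugated ethyl ester to the (E)-allylic alcohol, while the carboxylic acid, present as its aluminium carboxylate at −78 °C, is not reduced.

Step 11
Reactants: 20 allylic alcohol acid
Product: 22 isocupressic acid, via trilithium enediolate 21 (not isolated)
Conditions: LiN(i-Pr)2 (3.5 equiv), THF/DMPU, 0 to 40 °C; MeI (1.1 equiv), −78 to 0 °C; 1 M HCl
Reagents that add atoms: iodomethane CI
Why: Alkylation of the carboxylic acid dianion (the alkoxide is a spectator) should take place on the α face of the planar C4 enediolate, anti to the axial C20 methyl on C10, giving the equatorial methyl and axial carboxyl (4S) as in enolate alkylations of related resin acids; C-methylation of the dianion is much faster than O-methylation of the lithium alkoxide.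

Step 12
Reactants: 22 isocupressic acid; 23 palmitoyl chloride
Product: 24 CNP0323052.1 (isocupressic acid 15-palmitate)
Conditions: pyridine, DMAP (cat.), CH2Cl2, 0 °C
Reagents that add atoms: palmitoyl chloride (23) CCCCCCCCCCCCCCCC(Cl)=O
Why: DMAP-catalysed O-acylation of the primary allylic alcohol by the acid chloride should be selective, because the tertiary, axial C19 carboxylic acid is too hindered to compete.

Compound list
1 | (1R,5R)-(+)-verbenone, (1R,5R)-4,6,6-trimethylbicyclo[3.1.1]hept-3-en-2-one | CC1=CC(=O)[C@@H]2C[C@H]1C2(C)C | starting material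
2 | vinylmagnesium bromide | C=C[Mg]Br | starting material
3 | 4,6,6-trimethyl-2-(trimethylsilyloxy)-4-vinylbicyclo[3.1.1]hept-2-ene, bridgeheads as in 1, vinyl anti to the C(CH3)2 bridge | C[C@@]1(C=C)C=C(O[Si](C)(C)C)[C@@H]2C[C@H]1C2(C)C | intermediate
4 | but-3-en-2-one (methyl vinyl ketone) | C=CC(C)=O | starting material
5 | 4,6,6-trimethyl-3-[3-(trimethylsilyloxy)but-2-enyl]-4-vinylbicyclo[3.1.1]heptan-2-one, C3 chain anti to the bridge (cis to vinyl) | C[C@@]1(C=C)[C@H](CC=C(C)O[Si](C)(C)C)C(=O)[C@@H]2C[C@H]1C2(C)C | intermediate
6 | potassium C2–C3 enolate of 5 | C[C@@]1(C=C)C(CC=C(C)O[Si](C)(C)C)=C([O-])[C@@H]2C[C@H]1C2(C)C.[K+] | intermediate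
7 | 4,6,6-trimethyl-3-(3-oxobutyl)-4-vinylbicyclo[3.1.1]heptan-2-one, 3-oxobutyl syn to the C(CH3)2 bridge (trans to vinyl) | C[C@@]1(C=C)[C@@H](CCC(C)=O)C(=O)[C@@H]2C[C@H]1C2(C)C | intermediate
8 | triethyl phosphonoacetate | CCOC(=O)CP(=O)(OCC)OCC | starting material
9 | ethyl (2E)-3-methyl-5-(4,6,6-trimethyl-2-oxo-4-vinylbicyclo[3.1.1]hept-3-yl)pent-2-enoate, configuration as in 7 | C[C@@]1(C=C)[C@@H](CC/C(C)=C/C(=O)OCC)C(=O)[C@@H]2C[C@H]1C2(C)C | intermediate
10 | B-alkyl-9-borabicyclo[3.3.1]nonane from 9, boron on the terminal carbon of the former vinyl group | C[C@@]1(CCB3C4CCCC3CCC4)[C@@H](CC/C(C)=C/C(=O)OCC)C(=O)[C@@H]2C[C@H]1C2(C)C | intermediate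
11 | ethyl (2E)-5-[4-(2-iodoethyl)-4,6,6-trimethyl-2-oxobicyclo[3.1.1]hept-3-yl]-3-methylpent-2-enoate, configuration as in 7 | C[C@@]1(CCI)[C@@H](CC/C(C)=C/C(=O)OCC)C(=O)[C@@H]2C[C@H]1C2(C)C | intermediate
12 | ring-opened cyclohexene: C7=C8 trimethylsilyl enol ether, C5 2-iodopropan-2-yl (β), C10 CH3 (β) and CH2CH2I (α), C9 pentenoate chain (β) | C[C@@]1(CCI)[C@@H](CC/C(C)=C/C(=O)OCC)C(O[Si](C)(C)C)=CC[C@H]1C(C)(C)I | intermediate
13 | as 12 with C5 isopropenyl in place of 2-iodopropan-2-yl | C[C@@]1(CCI)[C@@H](CC/C(C)=C/C(=O)OCC)C(O[Si](C)(C)C)=CC[C@H]1C(C)=C | intermediate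
14 | ethyl (2E)-5-[2-(2-iodoethyl)-2-methyl-6-oxo-3-(prop-1-en-2-yl)cyclohexyl]-3-methylpent-2-enoate; C8 ketone, 9α-H (chain β), C10 CH3 β and CH2CH2I α, 5α-H (isopropenyl β) | C[C@@]1(CCI)[C@@H](CC/C(C)=C/C(=O)OCC)C(=O)CC[C@H]1C(C)=C | intermediate
15 | as 14 with C5 3-hydroxyprop-1-en-2-yl | C[C@@]1(CCI)[C@@H](CC/C(C)=C/C(=O)OCC)C(=O)CC[C@H]1C(=C)CO | intermediate
16 | as 14 with C5 3-oxoprop-1-en-2-yl (2-substituted acrolein) | C[C@@]1(CCI)[C@@H](CC/C(C)=C/C(=O)OCC)C(=O)CC[C@H]1C(=C)C=O | intermediate
17 | 2-[3-((3E)-5-ethoxy-3-methyl-5-oxopent-3-enyl)-2-(2-iodoethyl)-2-methyl-4-oxocyclohexyl]prop-2-enoic acid, ring configuration as in 14 | C[C@@]1(CCI)[C@@H](CC/C(C)=C/C(=O)OCC)C(=O)CC[C@H]1C(=C)C(O)=O | intermediate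
18 | 15-ethyl hydrogen (13E)-8-oxo-17,18-dinorlabd-13-ene-15,19-dioate; 5α-H, 9α-H, 10β-CH3, C4 epimer mixture | O=C1CC[C@@H]2[C@](C)(CCCC2C(O)=O)[C@H]1CC/C(C)=C/C(=O)OCC | intermediate
19 | 15-ethyl hydrogen (13E)-18-norlabda-8(17),13-diene-15,19-dioate, C4 epimer mixture | C=C1CC[C@@H]2[C@](C)(CCCC2C(O)=O)[C@H]1CC/C(C)=C/C(=O)OCC | intermediate
20 | (13E)-15-hydroxy-18-norlabda-8(17),13-dien-19-oic acid, C4 epimer mixture | C=C1CC[C@@H]2[C@](C)(CCCC2C(O)=O)[C@H]1CC/C(C)=C/CO | intermediate
21 | trilithium salt of 20 (C15 alkoxide and C4 enediolate) | C=C1CC[C@@H]2[C@](C)(CCCC2=C([O-])[O-])[C@H]1CC/C(C)=C/C[O-].[Li+].[Li+].[Li+] | intermediate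
22 | isocupressic acid, (4S,5R,9S,10R,13E)-15-hydroxylabda-8(17),13-dien-19-oic acid | C=C1CC[C@@H]2[C@](C)(CCC[C@]2(C)C(O)=O)[C@H]1CC/C(C)=C/CO | intermediate
23 | palmitoyl chloride (hexadecanoyl chloride) | CCCCCCCCCCCCCCCC(Cl)=O | starting material
24 | CNP0323052.1, (4S,5R,9S,10R,13E)-15-(hexadecanoyloxy)labda-8(17),13-dien-19-oic acid | C=C1CC[C@@H]2[C@](C)(CCC[C@]2(C)C(=O)O)[C@H]1CC/C(C)=C/COC(=O)CCCCCCCCCCCCCCC | target

Total step count: 12. Longest linear sequence: 12 steps (from 1).

Steps most likely to fail

Step 5. The ring opening may be accompanied by enolisation toward C9 (erosion of the C9 configuration), by dealkylation of the ethyl ester with Me3SiI, or by elimination toward C5 instead of toward a methyl group. The fallback sets out from 11 and returns to 14. Acylative fragmentation with BF3·OEt2 and Zn(OAc)2 in Ac2O should give the ring-opened C7–C8 enol acetate carrying the isopropenyl group F1, the tertiary cation losing a methyl proton to acetate. Ammonolysis of the enol acetate (NH3, MeOH, 0 °C) then gives 14.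

Step 2. Removal of the C9 proton may be slow, because it lies on the hindered bridge face, and facial control in the reprotonation may be incomplete. The fallback sets out from 3 and returns to 7, and installs the C9 hydrogen last without any deprotonation. Mannich reaction of 3 with dimethylmethyleneiminium iodide gives the β-dimethylaminomethyl ketone F2. Quaternisation with MeI and treatment with NaHCO3 gives the α-methylene ketone F3. Mukaiyama–Michael addition of 2-(trimethylsilyloxy)propene (Me3SiOTf cat., CH2Cl2, −78 °C) to the exocyclic carbon gives the C8–C9 silyl enol ether of the diketone F4. Cold dilute HCl protonates C9 from the open face and gives 7.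

Step 11. The unprotected trianion may undergo O-methylation at the alkoxide or carboxylate, enolisation of the hindered C4–H may be incomplete, and facial selectivity may suffer. The fallback sets out from 20 and returns to 22. Esterification with Me3SiCHN2 gives the hydroxy methyl ester F5, and silylation (t-BuMe2SiCl, imidazole) gives the silyl ether methyl ester F6. Ester enolate methylation (LiN(i-Pr)2, then MeI) gives the C4-methylated ester F7, and Bu4NF gives methyl isocupressate F8. Nucleophilic demethylation of the hindered ester with LiSPr in HMPA gives 22.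

Further compounds
F1 | step 5 | ring-opened enol acetate: as 14 with C7=C8 enol acetate in place of the C8 ketone | C[C@@]1(CCI)[C@@H](CC/C(C)=C/C(=O)OCC)C(OC(C)=O)=CC[C@H]1C(C)=C
F2 | step 2 | 3-(dimethylaminomethyl)-4,6,6-trimethyl-4-vinylbicyclo[3.1.1]heptan-2-one, aminomethyl anti to the bridge | C[C@@]1(C=C)[C@H](CN(C)C)C(=O)[C@@H]2C[C@H]1C2(C)C
F3 | step 2 | 4,6,6-trimethyl-3-methylene-4-vinylbicyclo[3.1.1]heptan-2-one | C[C@@]1(C=C)C(=C)C(=O)[C@@H]2C[C@H]1C2(C)C
F4 | step 2 | 4-[4,6,6-trimethyl-2-(trimethylsilyloxy)-4-vinylbicyclo[3.1.1]hept-2-en-3-yl]butan-2-one | C[C@@]1(C=C)C(CCC(C)=O)=C(O[Si](C)(C)C)[C@@H]2C[C@H]1C2(C)C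
F5 | step 11 | methyl (13E)-15-hydroxy-18-norlabda-8(17),13-dien-19-oate, C4 epimer mixture | C=C1CC[C@@H]2[C@](C)(CCCC2C(=O)OC)[C@H]1CC/C(C)=C/CO
F6 | step 11 | 15-O-tert-butyldimethylsilyl ether of F5 | C=C1CC[C@@H]2[C@](C)(CCCC2C(=O)OC)[C@H]1CC/C(C)=C/CO[Si](C)(C)C(C)(C)C
F7 | step 11 | methyl 15-O-tert-butyldimethylsilyl isocupressate | C=C1CC[C@@H]2[C@](C)(CCC[C@]2(C)C(=O)OC)[C@H]1CC/C(C)=C/CO[Si](C)(C)C(C)(C)C
F8 | step 11 | methyl isocupressate | C=C1CC[C@@H]2[C@](C)(CCC[C@]2(C)C(=O)OC)[C@H]1CC/C(C)=C/CO
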